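## The problem

The target is a cyclohexene (ring A, atoms C1–C6) with three adjacent substituted carbons. C1 carries the acyl carbon C7, C2 carries a 3,4-dimethoxyphenyl group (Ar1) and C6 carries a 4-hydroxy-3-methoxyphenyl group (Ar2); the ring alkene is C3=C4 and C5 is a methylene. C7 continues as the chelated enol of a 1,3-diketone that ends in a 4-hydroxy-3-methoxystyryl (feruloyl) unit. The configuration is (1S,2S,6S), with C7 cis to Ar2 and trans to Ar1. A direct [4+2] union of an aryl butadiene with an (E)-aryl enone would put C7 and Ar2 trans, so ring A needs its own stereocontrol. C6 is the only centre a catalyst can set in isolation. C1 sits between the two aryl-bearing carbons and is α to a carbonyl, so it must be set kinetically and never equilibrated, because a conformational estimate gives no reason to expect the target epimer to be the more stable one. C2 is both allylic and benzylic and has to be formed with the C3=C4 alkene already in its final place. The enolised unsaturated diketone (retro-Claisen cleavage, conjugate addition), the two free phenols and an alkene that could slip into conjugation with Ar1 or C7 will not survive rough treatment, so the diketone is made late and the phenols travel as silyl ethers. The enabling feature is that C7–C1–C2–C3=C4 is a γ,δ-unsaturated carbonyl unit (a Claisen retron) and that C4 is tied back to C1 through C5–C6. Re-forming an O–C4 bond therefore gives a six-membered lactone C7–C1–C6–C5–C4–O with a styryl arm on C4.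

## Retrosynthesis

**Diketone.** Target 28 is the bis-desilylated form of diketone 27. Compound 27 is cut between the central carbon of the diketone and the feruloyl carbonyl, giving methyl ketone 21 and the N-acylbenzotriazole 25. The neighbouring cut, between C7 and the central carbon, would make the crowded, epimerisable ring carbonyl the electrophile. The chosen cut makes ring A the nucleophile through its unhindered methyl group and delays the fragile unsaturated diketone to the penultimate step. The forward reaction must enolise the methyl group only, acylate on carbon, and be followed by a buffered fluoride deprotection.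

**One-carbon adjustments.** Ketone 21 is acid 18 plus one methyl group, added through the N-methoxy-N-methylamide 20 so that the ketone is released only at the quench. Donor 25 comes from ferulic acid 22 through its aryl silyl ether 24. These steps make no stereocentre; they must only leave C1 alone.

**Key disconnection.** In acid 18 the C1–C2 bond is cut and the O–C4 bond restored, with the alkene moving from C3=C4 to C2=C3. This gives the trans-4,6-disubstituted lactone 15 with a (Z)-styryl arm. Cutting C1–C6 and C2–C3 instead (a cycloaddition) leaves a regiochemical and an endo/exo question open. The Claisen cut has neither: the ring tether allows one boat array only. Lactone 15 has two 1,3-related stereocentres on a conformationally defined ring in place of three adjacent ones. The forward reaction must give clean O-silylation at C1 and a [3,3] shift that is faster than decomposition of the ketene acetal. It also needs a geometrically pure Z alkene, since Z gives Ar1 trans to C7 and E would give the all-cis isomer.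

**Lactone arylation.** The bond from Ar2 to the lactone (C6 of ring A) is cut, giving dihydropyranone 9 and boronic acid 14. This is preferred to building the aryl-bearing centre in an open chain because the existing carbinol centre and a chiral catalyst can act together on a half-chair. The reaction must add anti to the side chain and tolerate the lactone, the Z alkene and the silyl ether. An alkyne would compete for the aryl-rhodium species, so the triple bond must be reduced before this step.

**Unsaturated lactone.** Compound 9 is opened at its ring alkene (ring-closing metathesis) and at the ester C–O bond, giving acrylate 8, hence alcohol 6 and acryloyl chloride 7. The metathesis must load at the terminal alkene and leave the internal Z alkene untouched.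

**Dienol.** The Z alkene of 6 comes from the alkyne of propargylic alcohol 5 by syn semihydrogenation; a Z-selective olefination of a sensitive Z-enal is avoided. Alcohol 5 is cut at the allyl–carbinol bond to ynal 3, and 3 is cut at the formyl carbon to alkyne 1. The only absolute stereocontrol needed from a reagent in the whole route is the allylation of 3.

**Aryl donor.** Boronic acid 14 comes from aryl bromide 11 by halogen–metal exchange and borylation, and 11 from phenol 10 by silylation. Triisopropylsilyl is chosen because it must survive aqueous base, amide bases and a Grignard reagent before fluoride removes it.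

## Roads not taken

Alternative 1: Ring A is cut at C1–C6 and C2–C3. The forward step is an endo [4+2] cycloaddition of the (1E,3E)-1-aryl-4-silyl diene A2 with the (E)-cinnamoyl oxazolidinone A3, catalysed by Cu(SbF6)2 with a tert-butyl-bis(oxazoline). It gives adduct A1 with a C3 allylsilane, and protodesilylation then moves the alkene to C3=C4.
- Merits: two ring bonds and all three final stereocentres are set in one step, the absolute sense is catalyst-controlled, and the route is convergent and clearly shorter (about half the longest linear sequence of the chosen plan).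
- Weak points: a β-aryl acyl oxazolidinone is a sluggish dienophile toward an acyclic 1,4-disubstituted diene, so forcing conditions would erode endo selectivity and enantioselectivity. Regiochemistry depends on the aryl terminus outweighing the silyl terminus. The acid-mediated transposition has to spare two electron-rich arenes.
- Comparison: this road is better on step count and convergency. The chosen plan offers in return a ring closure with no regiochemical or endo/exo question and stereospecific transfer from one carbinol centre and one alkene geometry.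

Alternative 2: Ring A is cut at C3=C4. The forward step is ring-closing metathesis of the acyclic aldehyde A5 (vinyl on C2, allyl on C6) with the second-generation Grubbs catalyst RuCl2(H2IMes)(PCy3)(=CHPh), giving aldehyde A4.
- Merits: closure of a cyclohexene from a 1,7-diene is about as dependable as ring formation gets, and more dependable than the crowded sigmatropic shift used here.
- Weak points: the whole stereochemical problem moves into the open chain. A5 needs three adjacent stereocentres, the middle one α to an aldehyde and flanked by two benzylic carbons. That calls for a long sequence of acyclic stereocontrol with a constant risk of epimerisation at C1.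
- Comparison: the key step is safer than the chosen one, but the route to its substrate is longer and less certain. The chosen plan also uses a ring-closing metathesis, but on a substrate with one stereocentre.

Alternative 3: The C6–Ar2 and C1–C7 bonds are cut. The symmetric diene A7 (from Birch reduction of the biaryl) would react with aryl iodide A8, carbon monoxide and methanol under a chiral bis-phosphine complex of zerovalent palladium (from Pd2(dba)3). Syn addition anti to Ar1 would give ester A6.
- Merits: by far the shortest road; one step would set all three stereocentres from an achiral diene.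
- Weak points: an intermolecular, enantioselective arylcarbonylation of an unactivated ring alkene has no close precedent. The alkylpalladium intermediate has syn β-hydrogens, so Heck-type elimination competes with CO insertion. The 1,4-diene is prone to aromatise. Regiochemistry (aryl to the carbon remote from Ar1) is not secured by anything in the substrate.
- Comparison: if it worked it would beat the chosen plan on every count of economy. The chosen plan rests instead on reaction types that are each known on closely related substrates.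

Key step: step 9

## Route

Remarks on the chemistry:
- Ring A atoms are C1–C6 with C7 the exocyclic carbonyl carbon; locants inside compound names follow nomenclature rules, not this numbering.
- The target is drawn as its chelated enol tautomer.
- Assumption: (S,S)-2,5-diphenylbicyclo[2.2.2]octa-2,5-diene, (S,S)-Ph-bod*, is taken as the ligand enantiomer whose aryl delivery coincides with the substrate's own preference (attack anti to the side chain, giving 4S in lactone 15); the ligand is defined by that outcome.

Step 1
Reactants: 1 4-ethynyl-1,2-dimethoxybenzene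
Product: 3 3-(3,4-dimethoxyphenyl)prop-2-ynal, via lithium (3,4-dimethoxyphenyl)acetylide 2 (not isolated)
Conditions: n-BuLi, THF, −78 °C; DMF, −78 → 0 °C; poured into aq KH2PO4
Reagents that add atoms: N,N-dimethylformamide, CN(C)C=O
Why: Formylation of a lithium acetylide with DMF is a standard route to arylpropynals; the buffered inverse quench releases the aldehyde from the hemiaminal alkoxide before dimethylamine can add to the ynal.

Step 2
Reactants: 3 3-(3,4-dimethoxyphenyl)prop-2-ynal
Product: 5 (3R)-1-(3,4-dimethoxyphenyl)hex-5-en-1-yn-3-ol, via bis(isopinocampheyl)borinate ester 4 (not isolated)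
Conditions: lIpc2B(allyl) [from (−)-α-pinene], Et2O, −78 °C; then NaOH, H2O2, 0 → 23 °C
Reagents that add atoms: B-allylbis(isopinocampheyl)borane of the (−)-α-pinene series, C=CCB([C@H]1C[C@H]2C[C@@H]([C@@H]1C)C2(C)C)[C@H]1C[C@H]2C[C@@H]([C@@H]1C)C2(C)C
Why: Brown allylboration through a closed chair transition state; the reagent of the (−)-α-pinene series attacks the re face of aldehydes, which for an ynal (alkynyl ranks above allyl) is the R carbinol. The slim alkynyl group sits well in the chair, and oxidative work-up frees the alcohol from 4.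

Step 3
Reactants: 5 (3R)-1-(3,4-dimethoxyphenyl)hex-5-en-1-yn-3-ol
Product: 6 (1Z,3R)-1-(3,4-dimethoxyphenyl)hexa-1,5-dien-3-ol
Conditions: H2 (1 atm), Pd/CaCO3 poisoned with Pb(OAc)2 (Lindlar catalyst), quinoline, EtOAc, 23 °C, stopped at 1 equiv H2
Reagents that add atoms: none
Why: Lindlar semihydrogenation adds H2 syn and should give the Z alkene; the alkyne binds the poisoned surface far more strongly than the terminal alkene, which is spared if uptake is stopped at one equivalent. The carbinol centre is not touched.

Step 4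
Reactants: 6 (1Z,3R)-1-(3,4-dimethoxyphenyl)hexa-1,5-dien-3-ol; 7 acryloyl chloride
Product: 8 (1Z,3R)-1-(3,4-dimethoxyphenyl)hexa-1,5-dien-3-yl prop-2-enoate
Conditions: Et3N, CH2Cl2, −20 → 0 °C
Reagents that add atoms: none
Why: O-acylation of a secondary alcohol by an acid chloride; the mixture is kept cold and basic because the electron-rich allylic ester could ionise under acid.

Step 5
Reactants: 8 (1Z,3R)-1-(3,4-dimethoxyphenyl)hexa-1,5-dien-3-yl prop-2-enoate
Product: 9 (6R)-6-[(Z)-2-(3,4-dimethoxyphenyl)ethenyl]-5,6-dihydro-2H-pyran-2-one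
Conditions: first-generation Grubbs catalyst RuCl2(PCy3)2(=CHPh) (10 mol %), CH2Cl2 (0.005 M), 40 °C
Reagents that add atoms: none
Why: Ring-closing metathesis: the carbene loads at the terminal allyl alkene and closes onto the acrylate to the six-membered unsaturated lactone with loss of ethene, as is known for 6-styryl-5,6-dihydropyran-2-ones. The less active first-generation catalyst is chosen so that the internal Z alkene is left alone.

Step 6
Reactants: 10 4-bromo-2-methoxyphenol
Product: 11 (4-bromo-2-methoxyphenoxy)tri(propan-2-yl)silane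
Conditions: iPr3SiCl, imidazole, DMF, 23 °C
Reagents that add atoms: chlorotri(propan-2-yl)silane, CC(C)[Si](Cl)(C(C)C)C(C)C
Why: Standard silylation of a phenol; the triisopropylsilyl ether is chosen for its resistance to aqueous base (step 8), amide bases and Grignard reagents.

Step 7
Reactants: 11 (4-bromo-2-methoxyphenoxy)tri(propan-2-yl)silane
Product: 14 {3-methoxy-4-[tri(propan-2-yl)silyloxy]phenyl}boronic acid, via aryllithium 12 (not isolated), via diisopropyl arylboronate 13 (not isolated)
Conditions: n-BuLi, THF, −78 °C; B(OiPr)3, −78 → 23 °C; 1 M aq HCl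
Reagents that add atoms: triisopropyl borate, CC(C)OB(OC(C)C)OC(C)C; water, O
Why: Bromine–lithium exchange, borylation and hydrolysis; exchange is faster than ortho-lithiation, and the silyloxy group para to the carbanion cannot migrate.

Step 8
Reactants: 9 (6R)-6-[(Z)-2-(3,4-dimethoxyphenyl)ethenyl]-5,6-dihydro-2H-pyran-2-one; 14 {3-methoxy-4-[tri(propan-2-yl)silyloxy]phenyl}boronic acid
Product: 15 (4S,6R)-6-[(Z)-2-(3,4-dimethoxyphenyl)ethenyl]-4-{3-methoxy-4-[tri(propan-2-yl)silyloxy]phenyl}oxan-2-one (trans-4,6)
Conditions: [RhCl(C2H4)2]2 (2.5 mol %), (S,S)-Ph-bod* (5.5 mol %), KOH (10 mol %), 1,4-dioxane/H2O (10:1), 30 °C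
Reagents that add atoms: none
Why: Hayashi–Miyaura conjugate addition: an aryl complex of monovalent rhodium inserts the enoate and water protonates the resulting oxa-π-allyl species. The new centre (lactone position 4, later C6 of ring A) is set by aryl delivery anti to the pseudo-equatorial side chain, reinforced by the matched diene ligand, giving the trans lactone. The low temperature and catalytic hydroxide should spare the lactone, the Z alkene and the silyl ether.

Step 9
Reactants: 15 (4S,6R)-6-[(Z)-2-(3,4-dimethoxyphenyl)ethenyl]-4-{3-methoxy-4-[tri(propan-2-yl)silyloxy]phenyl}oxan-2-one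
Product: 18 (1S,2S,6S)-2-(3,4-dimethoxyphenyl)-6-{3-methoxy-4-[tri(propan-2-yl)silyloxy]phenyl}cyclohex-3-ene-1-carboxylic acid, via cyclic silyl ketene acetal 16 (not isolated), via trimethylsilyl ester 17 (not isolated)
Conditions: LiN(iPr)2, Me3SiCl/Et3N (internal quench), THF, −78 → 23 °C; toluene, 110 °C; then 1 M aq HCl, THF, 23 °C
Reagents that add atoms: none
Why: Kinetic deprotonation at the only enolisable position (C1) in the presence of Me3SiCl should give the cyclic O-silyl ketene acetal 16, an allyl vinyl ether whose six atoms C1=C7–O–C4–C3=C2 are already assembled. On heating, the half-chair with the styryl arm pseudo-axial and Ar2 pseudo-equatorial undergoes a suprafacial [3,3] sigmatropic shift (Ireland–Claisen rearrangement) that forms C1–C2, breaks O–C4 and creates C3=C4; the closest known reaction type is the ring contraction of alkenyl lactone silyl ketene acetals to cycloalkenecarboxylic acids. Ring A closes by this contraction: the two-carbon tether C5–C6 links the termini C4 and C1, so only a boat, bicyclo[2.2.2]octane-like array is possible and no chair competes. The same tether forces C5 and C2 to be cis on the new C3=C4 bond, which fixes the rotamer about C4–C3. C1 is controlled by the carbinol centre C4, because the new bond can form only on the face of the ketene acetal that carries the styryl arm; with the trans lactone this puts C7 cis to Ar2. C2 is controlled by the alkene geometry: in the eclipsed boat the Z substituent Ar1 lies over C6 and so ends trans to C7, whereas an E alkene would give the all-cis isomer. The step therefore needs a geometrically pure Z alkene (secured in step 3) and clean O-silylation (secured by the internal quench with Me3SiCl/Et3N). Dilute acid then hydrolyses the labile silyl ester 17 to acid 18 without touching the aryl silyl ether; the carbinol centre is consumed and the Ar2-bearing centre is carried over unchanged.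

Step 10
Reactants: 18 (1S,2S,6S)-2-(3,4-dimethoxyphenyl)-6-{3-methoxy-4-[tri(propan-2-yl)silyloxy]phenyl}cyclohex-3-ene-1-carboxylic acid
Product: 20 (1S,2S,6S)-2-(3,4-dimethoxyphenyl)-N-methoxy-6-{3-methoxy-4-[tri(propan-2-yl)silyloxy]phenyl}-N-methylcyclohex-3-ene-1-carboxamide, via acyl imidazole 19 (not isolated)
Conditions: 1,1'-carbonyldiimidazole, CH2Cl2, 23 °C; MeNH(OMe)·HCl, 23 → 40 °C
Reagents that add atoms: N,O-dimethylhydroxylamine hydrochloride, CNOC.Cl
Why: Activation as the acyl imidazole and aminolysis give the N-methoxy-N-methylamide without strong base, so C1 is not enolised.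

Step 11
Reactants: 20 (1S,2S,6S)-2-(3,4-dimethoxyphenyl)-N-methoxy-6-{3-methoxy-4-[tri(propan-2-yl)silyloxy]phenyl}-N-methylcyclohex-3-ene-1-carboxamide
Product: 21 1-[(1S,2S,6S)-2-(3,4-dimethoxyphenyl)-6-{3-methoxy-4-[tri(propan-2-yl)silyloxy]phenyl}cyclohex-3-en-1-yl]ethan-1-one
Conditions: MeMgBr, THF, 0 °C; aq NH4Cl
Reagents that add atoms: methylmagnesium bromide, C[Mg]Br
Why: Weinreb ketone synthesis: the magnesium chelate of the tetrahedral adduct prevents over-addition and releases the ketone only at the quench, so C1 is never a ketone α-carbon in basic solution.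

Step 12
Reactants: 22 ferulic acid, (E)-3-(4-hydroxy-3-methoxyphenyl)prop-2-enoic acid
Product: 24 (E)-3-[4-(tert-butyldimethylsilyloxy)-3-methoxyphenyl]prop-2-enoic acid, via bis-silylated ferulate 23 (not isolated)
Conditions: TBSCl (2.5 equiv), imidazole, DMF, 23 °C; then AcOH, THF/H2O, 23 °C
Reagents that add atoms: tert-butylchlorodimethylsilane, CC(C)(C)[Si](C)(C)Cl
Why: Exhaustive silylation followed by selective hydrolysis: a silyl ester is far more labile than an aryl silyl ether, so mild aqueous acid frees only the carboxylic acid.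

Step 13
Reactants: 24 (E)-3-[4-(tert-butyldimethylsilyloxy)-3-methoxyphenyl]prop-2-enoic acid
Product: 25 (E)-1-(1H-benzotriazol-1-yl)-3-[4-(tert-butyldimethylsilyloxy)-3-methoxyphenyl]prop-2-en-1-one
Conditions: 1H-benzotriazole (4 equiv), SOCl2 (1.05 equiv), CH2Cl2, 23 °C
Reagents that add atoms: 1H-benzotriazole, c1ccc2[nH]nnc2c1
Why: One-flask conversion of a carboxylic acid into its N-acylbenzotriazole through sulfinyl-activated benzotriazole; the excess benzotriazole buffers HCl, so the aryl silyl ether and the E alkene should survive, and the product is a neutral, storable acyl donor.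

Step 14
Reactants: 21 1-[(1S,2S,6S)-2-(3,4-dimethoxyphenyl)-6-{3-methoxy-4-[tri(propan-2-yl)silyloxy]phenyl}cyclohex-3-en-1-yl]ethan-1-one; 25 (E)-1-(1H-benzotriazol-1-yl)-3-[4-(tert-butyldimethylsilyloxy)-3-methoxyphenyl]prop-2-en-1-one
Product: 27 (2Z,4E)-5-[4-(tert-butyldimethylsilyloxy)-3-methoxyphenyl]-1-[(1S,2S,6S)-2-(3,4-dimethoxyphenyl)-6-{3-methoxy-4-[tri(propan-2-yl)silyloxy]phenyl}cyclohex-3-en-1-yl]-3-hydroxypenta-2,4-dien-1-one, via lithium enolate 26 (not isolated)
Conditions: LiN(SiMe3)2 (2.2 equiv), THF, −78 °C; 25, −78 → −20 °C; aq NH4Cl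
Reagents that add atoms: none
Why: Crossed Claisen-type C-acylation of a kinetic methyl ketone enolate by an N-acylbenzotriazole, a known route to 1,3-diketones; the bulky base removes a methyl proton, not the hindered C1–H. The second equivalent of base turns the product into its diketonate, which stops further acylation and keeps C1 configurationally safe.

Step 15
Reactants: 27 (2Z,4E)-5-[4-(tert-butyldimethylsilyloxy)-3-methoxyphenyl]-1-[(1S,2S,6S)-2-(3,4-dimethoxyphenyl)-6-{3-methoxy-4-[tri(propan-2-yl)silyloxy]phenyl}cyclohex-3-en-1-yl]-3-hydroxypenta-2,4-dien-1-one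
Product: 28 (2Z,4E)-1-[(1S,2S,6S)-2-(3,4-dimethoxyphenyl)-6-(4-hydroxy-3-methoxyphenyl)cyclohex-3-en-1-yl]-3-hydroxy-5-(4-hydroxy-3-methoxyphenyl)penta-2,4-dien-1-one (CNP0290899.2)
Conditions: Bu4NF, AcOH, THF, 0 → 23 °C
Reagents that add atoms: none
Why: Fluoride cleaves both aryl silyl ethers; the acetic acid buffer keeps the medium from becoming basic enough for retro-Claisen cleavage, epimerisation at C1 or oxidation of the phenoxides.

## Compound list

1 | 4-ethynyl-1,2-dimethoxybenzene | COc1ccc(C#C)cc1OC | starting material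
2 | lithium (3,4-dimethoxyphenyl)acetylide | [Li]C#Cc1ccc(OC)c(OC)c1 | intermediate (not isolated)
3 | 3-(3,4-dimethoxyphenyl)prop-2-ynal | O=CC#Cc1ccc(OC)c(OC)c1 | intermediate
4 | (3R)-1-(3,4-dimethoxyphenyl)hex-5-en-1-yn-3-yl bis(isopinocampheyl)borinate, (−)-α-pinene series | C=CC[C@@H](OB([C@H]1C[C@H]2C[C@@H]([C@@H]1C)C2(C)C)[C@H]1C[C@H]2C[C@@H]([C@@H]1C)C2(C)C)C#Cc1ccc(OC)c(OC)c1 | intermediate (not isolated)
5 | (3R)-1-(3,4-dimethoxyphenyl)hex-5-en-1-yn-3-ol | C=CC[C@@H](O)C#Cc1ccc(OC)c(OC)c1 | intermediate
6 | (1Z,3R)-1-(3,4-dimethoxyphenyl)hexa-1,5-dien-3-ol | C=CC[C@@H](O)/C=C\c1ccc(OC)c(OC)c1 | intermediate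
7 | acryloyl chloride | C=CC(Cl)=O | starting material
8 | (1Z,3R)-1-(3,4-dimethoxyphenyl)hexa-1,5-dien-3-yl prop-2-enoate | C=CC[C@@H](OC(=O)C=C)/C=C\c1ccc(OC)c(OC)c1 | intermediate
9 | (6R)-6-[(Z)-2-(3,4-dimethoxyphenyl)ethenyl]-5,6-dihydro-2H-pyran-2-one | O=C1C=CC[C@H](/C=C\c2ccc(OC)c(OC)c2)O1 | intermediate
10 | 4-bromo-2-methoxyphenol | COc1cc(Br)ccc1O | starting material
11 | (4-bromo-2-methoxyphenoxy)tri(propan-2-yl)silane | COc1cc(Br)ccc1O[Si](C(C)C)(C(C)C)C(C)C | intermediate
12 | {3-methoxy-4-[tri(propan-2-yl)silyloxy]phenyl}lithium | [Li]c1ccc(O[Si](C(C)C)(C(C)C)C(C)C)c(OC)c1 | intermediate (not isolated)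
13 | dipropan-2-yl {3-methoxy-4-[tri(propan-2-yl)silyloxy]phenyl}boronate | CC(C)OB(OC(C)C)c1ccc(O[Si](C(C)C)(C(C)C)C(C)C)c(OC)c1 | intermediate (not isolated)
14 | {3-methoxy-4-[tri(propan-2-yl)silyloxy]phenyl}boronic acid | OB(O)c1ccc(O[Si](C(C)C)(C(C)C)C(C)C)c(OC)c1 | intermediate
15 | (4S,6R)-6-[(Z)-2-(3,4-dimethoxyphenyl)ethenyl]-4-{3-methoxy-4-[tri(propan-2-yl)silyloxy]phenyl}oxan-2-one (trans) | O=C1C[C@@H](c2ccc(O[Si](C(C)C)(C(C)C)C(C)C)c(OC)c2)C[C@H](/C=C\c3ccc(OC)c(OC)c3)O1 | intermediate
16 | trimethyl{[(2R,4S)-2-[(Z)-2-(3,4-dimethoxyphenyl)ethenyl]-4-{3-methoxy-4-[tri(propan-2-yl)silyloxy]phenyl}-3,4-dihydro-2H-pyran-6-yl]oxy}silane | C[Si](C)(C)OC1=C[C@@H](c2ccc(O[Si](C(C)C)(C(C)C)C(C)C)c(OC)c2)C[C@H](/C=C\c3ccc(OC)c(OC)c3)O1 | intermediate (not isolated)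
17 | trimethylsilyl (1S,2S,6S)-2-(3,4-dimethoxyphenyl)-6-{3-methoxy-4-[tri(propan-2-yl)silyloxy]phenyl}cyclohex-3-ene-1-carboxylate | C[Si](C)(C)OC(=O)[C@@H]1[C@@H](c2ccc(OC)c(OC)c2)C=CC[C@@H]1c3ccc(O[Si](C(C)C)(C(C)C)C(C)C)c(OC)c3 | intermediate (not isolated)
18 | (1S,2S,6S)-2-(3,4-dimethoxyphenyl)-6-{3-methoxy-4-[tri(propan-2-yl)silyloxy]phenyl}cyclohex-3-ene-1-carboxylic acid | OC(=O)[C@@H]1[C@@H](c2ccc(OC)c(OC)c2)C=CC[C@@H]1c3ccc(O[Si](C(C)C)(C(C)C)C(C)C)c(OC)c3 | intermediate
19 | [(1S,2S,6S)-2-(3,4-dimethoxyphenyl)-6-{3-methoxy-4-[tri(propan-2-yl)silyloxy]phenyl}cyclohex-3-en-1-yl](1H-imidazol-1-yl)methanone | O=C(n1ccnc1)[C@@H]1[C@@H](c2ccc(OC)c(OC)c2)C=CC[C@@H]1c3ccc(O[Si](C(C)C)(C(C)C)C(C)C)c(OC)c3 | intermediate (not isolated)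
20 | (1S,2S,6S)-2-(3,4-dimethoxyphenyl)-N-methoxy-6-{3-methoxy-4-[tri(propan-2-yl)silyloxy]phenyl}-N-methylcyclohex-3-ene-1-carboxamide | CON(C)C(=O)[C@@H]1[C@@H](c2ccc(OC)c(OC)c2)C=CC[C@@H]1c3ccc(O[Si](C(C)C)(C(C)C)C(C)C)c(OC)c3 | intermediate
21 | 1-[(1S,2S,6S)-2-(3,4-dimethoxyphenyl)-6-{3-methoxy-4-[tri(propan-2-yl)silyloxy]phenyl}cyclohex-3-en-1-yl]ethan-1-one | CC(=O)[C@@H]1[C@@H](c2ccc(OC)c(OC)c2)C=CC[C@@H]1c3ccc(O[Si](C(C)C)(C(C)C)C(C)C)c(OC)c3 | intermediate
22 | ferulic acid, (E)-3-(4-hydroxy-3-methoxyphenyl)prop-2-enoic acid | COc1cc(/C=C/C(=O)O)ccc1O | starting material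
23 | tert-butyldimethylsilyl (E)-3-[4-(tert-butyldimethylsilyloxy)-3-methoxyphenyl]prop-2-enoate | COc1cc(/C=C/C(=O)O[Si](C)(C)C(C)(C)C)ccc1O[Si](C)(C)C(C)(C)C | intermediate (not isolated)
24 | (E)-3-[4-(tert-butyldimethylsilyloxy)-3-methoxyphenyl]prop-2-enoic acid | COc1cc(/C=C/C(=O)O)ccc1O[Si](C)(C)C(C)(C)C | intermediate
25 | (E)-1-(1H-benzotriazol-1-yl)-3-[4-(tert-butyldimethylsilyloxy)-3-methoxyphenyl]prop-2-en-1-one | COc1cc(/C=C/C(=O)n2nnc3ccccc32)ccc1O[Si](C)(C)C(C)(C)C | intermediate
26 | lithium 1-[(1S,2S,6S)-2-(3,4-dimethoxyphenyl)-6-{3-methoxy-4-[tri(propan-2-yl)silyloxy]phenyl}cyclohex-3-en-1-yl]ethen-1-olate | [Li]OC(=C)[C@@H]1[C@@H](c2ccc(OC)c(OC)c2)C=CC[C@@H]1c3ccc(O[Si](C(C)C)(C(C)C)C(C)C)c(OC)c3 | intermediate (not isolated)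
27 | (2Z,4E)-5-[4-(tert-butyldimethylsilyloxy)-3-methoxyphenyl]-1-[(1S,2S,6S)-2-(3,4-dimethoxyphenyl)-6-{3-methoxy-4-[tri(propan-2-yl)silyloxy]phenyl}cyclohex-3-en-1-yl]-3-hydroxypenta-2,4-dien-1-one | COc1cc(/C=C/C(O)=C/C(=O)[C@@H]2[C@@H](c3ccc(OC)c(OC)c3)C=CC[C@@H]2c2ccc(O[Si](C(C)C)(C(C)C)C(C)C)c(OC)c2)ccc1O[Si](C)(C)C(C)(C)C | intermediate
28 | (2Z,4E)-1-[(1S,2S,6S)-2-(3,4-dimethoxyphenyl)-6-(4-hydroxy-3-methoxyphenyl)cyclohex-3-en-1-yl]-3-hydroxy-5-(4-hydroxy-3-methoxyphenyl)penta-2,4-dien-1-one | COc1cc(/C=C/C(O)=C/C(=O)[C@@H]2[C@@H](c3ccc(OC)c(OC)c3)C=CC[C@@H]2c2ccc(O)c(OC)c2)ccc1O | target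

## Step count and risk

Total: 15 steps. Longest linear sequence: 11 steps (steps 1, 2, 3, 4, 5, 8, 9, 10, 11, 14, 15).

**Step 9 (key step).**
- What may go wrong: the boat array is crowded because the Z aryl group must sit over C6 and beside C5. The shift may then be slower than loss of the ketene acetal by adventitious hydrolysis or C-silylation. Incomplete trapping of the lactone enolate would also lead to self-condensation.
- Fallback: ring A would be closed by an endo Diels–Alder reaction that forms C1–C6 and C2–C3. It sets out from bromide 11 and returns at acid 18.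
  - Bromine–lithium exchange (n-BuLi) and formylation with DMF give 3-methoxy-4-[tri(propan-2-yl)silyloxy]benzaldehyde F1.
  - Peterson olefination with lithiated 1,3-bis(trimethylsilyl)propene (MgBr2 added to favour the E,E isomer) gives (1E,3E)-1-{3-methoxy-4-[tri(propan-2-yl)silyloxy]phenyl}-4-(trimethylsilyl)buta-1,3-diene F2.
  - Commercial (E)-3-(3,4-dimethoxyphenyl)prop-2-enoic acid is converted through its pivaloyl mixed anhydride into 3-[(E)-3-(3,4-dimethoxyphenyl)prop-2-enoyl]-1,3-oxazolidin-2-one F3.
  - Cu(SbF6)2 with the enantiomer of 2,2'-isopropylidenebis(4-tert-butyl-2-oxazoline) that exposes the required face should join F2 and F3 to the endo cycloadduct F4. It carries the allylsilane at C3 and a C4=C5 alkene, with C7 cis to Ar2 and trans to Ar1.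
  - Protodesilylation with CF3CO2H (SE2′: proton to C5, alkene to C3=C4) gives the transposed imide F5.
  - LiOH/H2O2 removes the oxazolidinone and delivers 18.

**Step 8.**
- What may go wrong: hydroxide may open the lactone, the labile allylic C–O bond may ionise before carbometalation, or a mismatched ligand may lower the trans selectivity.
- Fallback: substrate-controlled organocopper addition. It sets out from 9 (with bromide 11 as aryl source) and returns at 15.
  - Bromide 11 is converted by bromine–lithium exchange (n-BuLi) and CuBr·SMe2 into lithium bis{3-methoxy-4-[tri(propan-2-yl)silyloxy]phenyl}cuprate F6, a diarylcuprate of monovalent copper.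
  - F6 adds to 9 at −78 °C in the presence of Me3SiCl by axial attack anti to the side chain.
  - Aqueous work-up gives 15; alternatively the silyl ketene acetal formed in this addition, which is 16, is carried straight into the thermal stage of step 9.

**Step 5.**
- What may go wrong: metathesis at the Z-styryl alkene (isomerisation to E, or excision of the aryl alkene) may compete with ring closure, because a Z-1,2-disubstituted alkene is the more reactive kind toward ruthenium carbenes.
- Fallback: the alkyne is kept through the ring closure. It sets out from alcohol 5 and returns at 9.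
  - Acrylation (acryloyl chloride 7, Et3N) gives (3R)-1-(3,4-dimethoxyphenyl)hex-5-en-1-yn-3-yl prop-2-enoate F7.
  - Ring-closing metathesis gives (6R)-6-[(3,4-dimethoxyphenyl)ethynyl]-5,6-dihydro-2H-pyran-2-one F8. Closure of the carbene onto the triple bond would need a four-membered ring, so the alkyne should be a spectator.
  - Semihydrogenation over Pd/CaCO3 poisoned with Pb(OAc)2 then gives 9, on a substrate that no longer has a terminal alkene.

**Step 14.**
- What may go wrong: O-acylation or double acylation, conjugate addition of the enolate to the cinnamoyl acceptor, or proton exchange between enolate and ketone that epimerises C1.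
- Fallback: aldol addition followed by oxidation. It sets out from ketone 21 and returns at 27.
  - Enolate 26 (from 21 and LiN(SiMe3)2, −78 °C) adds to (E)-3-[4-(tert-butyldimethylsilyloxy)-3-methoxyphenyl]prop-2-enal F9, itself made from commercial 4-hydroxy-3-methoxycinnamaldehyde, TBSCl and imidazole.
  - This gives the β-hydroxy ketone F10 as a mixture at the carbinol carbon, which is of no consequence.
  - Dess–Martin periodinane oxidises F10 to 27.

## Further compounds

F1 | step 9 | 3-methoxy-4-[tri(propan-2-yl)silyloxy]benzaldehyde | COc1cc(C=O)ccc1O[Si](C(C)C)(C(C)C)C(C)C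
F2 | step 9 | (1E,3E)-1-{3-methoxy-4-[tri(propan-2-yl)silyloxy]phenyl}-4-(trimethylsilyl)buta-1,3-diene | C[Si](C)(C)/C=C/C=C/c1ccc(O[Si](C(C)C)(C(C)C)C(C)C)c(OC)c1
F3 | step 9 | 3-[(E)-3-(3,4-dimethoxyphenyl)prop-2-enoyl]-1,3-oxazolidin-2-one | COc1ccc(/C=C/C(=O)N2CCOC2=O)cc1OC
F4 | step 9 | endo cycloadduct: 3-{[2-(3,4-dimethoxyphenyl)-6-{3-methoxy-4-[tri(propan-2-yl)silyloxy]phenyl}-3-(trimethylsilyl)cyclohex-4-en-1-yl]carbonyl}-1,3-oxazolidin-2-one, C7 cis to Ar2 and to the silyl group, trans to Ar1 | O=C(N1CCOC1=O)[C@@H]2[C@@H](c3ccc(OC)c(OC)c3)[C@H]([Si](C)(C)C)C=C[C@@H]2c4ccc(O[Si](C(C)C)(C(C)C)C(C)C)c(OC)c4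
F5 | step 9 | 3-{[(1S,2S,6S)-2-(3,4-dimethoxyphenyl)-6-{3-methoxy-4-[tri(propan-2-yl)silyloxy]phenyl}cyclohex-3-en-1-yl]carbonyl}-1,3-oxazolidin-2-one | O=C(N1CCOC1=O)[C@@H]2[C@@H](c3ccc(OC)c(OC)c3)C=CC[C@@H]2c4ccc(O[Si](C(C)C)(C(C)C)C(C)C)c(OC)c4
F6 | step 8 | lithium bis{3-methoxy-4-[tri(propan-2-yl)silyloxy]phenyl}cuprate | [Li+].COc1cc([Cu-]c2ccc(O[Si](C(C)C)(C(C)C)C(C)C)c(OC)c2)ccc1O[Si](C(C)C)(C(C)C)C(C)C
F7 | step 5 | (3R)-1-(3,4-dimethoxyphenyl)hex-5-en-1-yn-3-yl prop-2-enoate | C=CC[C@@H](OC(=O)C=C)C#Cc1ccc(OC)c(OC)c1
F8 | step 5 | (6R)-6-[(3,4-dimethoxyphenyl)ethynyl]-5,6-dihydro-2H-pyran-2-one | O=C1C=CC[C@H](C#Cc2ccc(OC)c(OC)c2)O1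
F9 | step 14 | (E)-3-[4-(tert-butyldimethylsilyloxy)-3-methoxyphenyl]prop-2-enal | COc1cc(/C=C/C=O)ccc1O[Si](C)(C)C(C)(C)C
F10 | step 14 | (E)-5-[4-(tert-butyldimethylsilyloxy)-3-methoxyphenyl]-1-[(1S,2S,6S)-2-(3,4-dimethoxyphenyl)-6-{3-methoxy-4-[tri(propan-2-yl)silyloxy]phenyl}cyclohex-3-en-1-yl]-3-hydroxypent-4-en-1-one (both carbinol epimers) | COc1cc(/C=C/C(O)CC(=O)[C@@H]2[C@@H](c3ccc(OC)c(OC)c3)C=CC[C@@H]2c2ccc(O[Si](C(C)C)(C(C)C)C(C)C)c(OC)c2)ccc1O[Si](C)(C)C(C)(C)C
A1 | alternative 1 | endo cycloadduct: 3-{[6-[4-(tert-butyldimethylsilyloxy)-3-methoxyphenyl]-2-(3,4-dimethoxyphenyl)-3-(trimethylsilyl)cyclohex-4-en-1-yl]carbonyl}-1,3-oxazolidin-2-one, C7 cis to Ar2 and to the silyl group, trans to Ar1 | O=C(N1CCOC1=O)[C@@H]2[C@@H](c3ccc(OC)c(OC)c3)[C@H]([Si](C)(C)C)C=C[C@@H]2c4ccc(O[Si](C)(C)C(C)(C)C)c(OC)c4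
A2 | alternative 1 | (1E,3E)-1-[4-(tert-butyldimethylsilyloxy)-3-methoxyphenyl]-4-(trimethylsilyl)buta-1,3-diene | C[Si](C)(C)/C=C/C=C/c1ccc(O[Si](C)(C)C(C)(C)C)c(OC)c1
A3 | alternative 1 | 3-[(E)-3-(3,4-dimethoxyphenyl)prop-2-enoyl]-1,3-oxazolidin-2-one | COc1ccc(/C=C/C(=O)N2CCOC2=O)cc1OC
A4 | alternative 2 | (1S,2S,6S)-6-[4-(tert-butyldimethylsilyloxy)-3-methoxyphenyl]-2-(3,4-dimethoxyphenyl)cyclohex-3-ene-1-carbaldehyde | O=C[C@@H]1[C@@H](c2ccc(OC)c(OC)c2)C=CC[C@@H]1c3ccc(O[Si](C)(C)C(C)(C)C)c(OC)c3
A5 | alternative 2 | acyclic aldehyde: 3-[4-(tert-butyldimethylsilyloxy)-3-methoxyphenyl]-2-[1-(3,4-dimethoxyphenyl)prop-2-enyl]hex-5-enal with the three stereocentres as in A4 | O=C[C@H]([C@H](C=C)c1ccc(OC)c(OC)c1)[C@H](CC=C)c1ccc(O[Si](C)(C)C(C)(C)C)c(OC)c1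
A6 | alternative 3 | methyl (1S,2S,6S)-6-[4-(tert-butyldimethylsilyloxy)-3-methoxyphenyl]-2-(3,4-dimethoxyphenyl)cyclohex-3-ene-1-carboxylate | COC(=O)[C@@H]1[C@@H](c2ccc(OC)c(OC)c2)C=CC[C@@H]1c3ccc(O[Si](C)(C)C(C)(C)C)c(OC)c3
A7 | alternative 3 | 4-(cyclohexa-2,5-dien-1-yl)-1,2-dimethoxybenzene | COc1ccc(C2C=CCC=C2)cc1OC
A8 | alternative 3 | tert-butyl(4-iodo-2-methoxyphenoxy)dimethylsilane | COc1cc(I)ccc1O[Si](C)(C)C(C)(C)C
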